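**Plan**

- Retrosynthesis (labdane numbering): remove the C15 silyl group and the C7 acetate (7β-O by inversion of a 7α-alcohol that comes from a 7α,8α-epoxide of a Δ7 olefin). Cut C14–C15 and C13–C16 (alkyne carboalumination) and C11–C12 (borane alkylation at a C9=C11 methylene).
- Then cut ring A at C1–C2 and C3–C4 in one operation. This leaves a monocyclic ring B aldehyde ester and a two-carbon vinylphosphonium unit.
- Enabling feature: C4 is α to the C19 ester carbonyl (donor), and C1 is a CH2 on the quaternary C10, so it can be carried as a non-enolisable aldehyde (acceptor). Both hang 1,4 across the C5–C10 bond of ring B, so the C2–C3 bridge of ring A can be inserted as one unit.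
- Forward: (R)-carvone supplies ring B (C5–C10, C17) and the isopropenyl carbons C4/C18/C19. Two α′-alkylations build C10, a Wittig reaction gives C9=C11, the annulation closes ring A, the side chain is grown from C11, and ring B is oxidised last.
- Stereochemistry: C5 from (R)-carvone; C10 by alkylation anti to the C5 substituent; C4 in the key step (enolate face anti to C10); C9 by hydroboration anti to the C20 methyl; C7 by α-epoxidation then Mitsunobu inversion; 13E by syn-carbometalation.

Key step: step 8

Remark: atom positions are given in labdane numbering throughout. Compound 2 is a mixture of C10 epimers and compounds 6–10 are mixtures of C4 epimers; both centres are planarised again (steps 2 and 8), so this is of no consequence.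

**Route**

Step 1
Reactants: 1 (R)-(−)-carvone
Product: 2 (5R)-2,6-dimethyl-5-(prop-1-en-2-yl)cyclohex-2-en-1-one (6-methylcarvone; both C6 epimers)
Conditions: LiN(iPr)2, THF, −78 °C; MeI, −78 → 0 °C
Reagents that add atoms: iodomethane, CI
Why: Kinetic deprotonation at the α′ carbon (future C10) gives the cross-conjugated lithium enolate, which should be C-methylated in an SN2 enolate alkylation to install C20.

Step 2
Reactants: 2 (5R)-2,6-dimethyl-5-(prop-1-en-2-yl)cyclohex-2-en-1-one
Product: 4 6-(dimethoxymethyl)-2,6-dimethyl-5-(prop-1-en-2-yl)cyclohex-2-en-1-one (CH(OMe)2 trans and 6-methyl cis to the isopropenyl group), via trimethylsilyl dienol ether 3 (not isolated)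
Conditions: LiN(iPr)2, THF, −78 °C; Me3SiCl; filtration in pentane; HC(OMe)3, Me3SiOTf (5 mol%), CH2Cl2, −78 °C
Reagents that add atoms: trimethyl orthoformate, COC(OC)OC
Why: In this Mukaiyama-type alkylation the dimethoxycarbenium ion should attack the kinetic silyl dienol ether anti to the adjacent isopropenyl group, which sets the quaternary C10 with the masked C1 aldehyde trans and the methyl cis to the C5 substituent.

Step 3
Reactants: 4 6-(dimethoxymethyl)-2,6-dimethyl-5-(prop-1-en-2-yl)cyclohex-2-en-1-one
Product: 5 5-(dimethoxymethyl)-1,5-dimethyl-6-methylidene-4-(prop-1-en-2-yl)cyclohexene (same relative configuration)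
Conditions: Ph3PCH3Br, KOtBu, toluene, 90 °C
Reagents that add atoms: methyltriphenylphosphonium bromide, C[P+](c1ccccc1)(c1ccccc1)c1ccccc1.[Br-]
Why: Wittig methylenation of the hindered ketone, which has no α′-hydrogen left, should introduce C11 and mask the base-sensitive enone as a diene for the key step.

Step 4
Reactants: 5 5-(dimethoxymethyl)-1,5-dimethyl-6-methylidene-4-(prop-1-en-2-yl)cyclohexene
Product: 7 2-[2-(dimethoxymethyl)-2,4-dimethyl-3-methylidenecyclohex-4-en-1-yl]propan-1-ol (both C4 epimers), via B-alkyl-9-borabicyclononane 6 (not isolated)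
Conditions: 9-BBN (1.1 equiv), THF, 0 °C → rt; NaOH, H2O2, 0 °C
Reagents that add atoms: hydrogen peroxide, OO
Why: Anti-Markovnikov hydroboration–oxidation with 9-BBN should take the isolated 1,1-disubstituted isopropenyl alkene well ahead of the hindered conjugated diene, placing oxygen on C19.

Step 5
Reactants: 7 2-[2-(dimethoxymethyl)-2,4-dimethyl-3-methylidenecyclohex-4-en-1-yl]propan-1-ol
Product: 8 2-[2-(dimethoxymethyl)-2,4-dimethyl-3-methylidenecyclohex-4-en-1-yl]propanoic acid
Conditions: TEMPO (20 mol%), PhI(OAc)2 (2.2 equiv), MeCN/pH 7 phosphate buffer, rt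
Reagents that add atoms: water, O
Why: Oxoammonium-catalysed oxidation of the primary alcohol through the aldehyde hydrate should give the acid under buffered conditions that leave the acetal and the diene intact.

Step 6
Reactants: 8 2-[2-(dimethoxymethyl)-2,4-dimethyl-3-methylidenecyclohex-4-en-1-yl]propanoic acid
Product: 9 methyl 2-[2-(dimethoxymethyl)-2,4-dimethyl-3-methylidenecyclohex-4-en-1-yl]propanoate
Conditions: MeI, K2CO3, DMF, rt
Reagents that add atoms: iodomethane, CI
Why: SN2 O-alkylation of the carboxylate should give the C19 methyl ester without touching the acetal.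

Step 7
Reactants: 9 methyl 2-[2-(dimethoxymethyl)-2,4-dimethyl-3-methylidenecyclohex-4-en-1-yl]propanoate
Product: 10 methyl 2-(2-formyl-2,4-dimethyl-3-methylidenecyclohex-4-en-1-yl)propanoate
Conditions: PPTS (cat.), acetone/H2O, 50 °C
Reagents that add atoms: water, O
Why: Mild acid-catalysed acetal hydrolysis should release the neopentyl, non-enolisable C1 aldehyde while the methyl ester and the diene survive.

Step 8
Reactants: 10 methyl 2-(2-formyl-2,4-dimethyl-3-methylidenecyclohex-4-en-1-yl)propanoate
Product: 13 methyl 12,13,14,15,16-pentanorlabda-1,7,9(11)-trien-19-oate (trans-fused; 5α-H; 10β-methyl; CO2Me axial on the β face of C4), via lithium ester enolate 11 (not isolated), via phosphorus ylide 12 (not isolated)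
Conditions: lithium 2,2,6,6-tetramethylpiperidide (1.1 equiv), THF, −78 °C; vinyltriphenylphosphonium bromide, −78 °C → rt, then 50 °C
Reagents that add atoms: vinyltriphenylphosphonium bromide, C=C[P+](c1ccccc1)(c1ccccc1)c1ccccc1.[Br-]
Why: The amide base, which has no β-hydrogen and is too hindered to add to the neopentyl aldehyde, deprotonates C4; the enolate adds in Michael fashion to the vinylphosphonium salt to form C3–C4 and the ylide 12 at C2, and the ylide closes ring A by intramolecular Wittig olefination of the C1 aldehyde to form C1=C2. The closest known reaction type is the Schweizer annulation, in which a carbanion carrying a tethered carbonyl group adds to vinyltriphenylphosphonium bromide and the resulting ylide cyclises to a cycloalkene. Ring A (C1–C5, C10) closes by attack of the ylide carbon C2 on the exocyclic C1=O (6-exo-trig carbonyl addition along the C2–C3–C4–C5–C10–C1 chain) followed by oxaphosphetane collapse, which can only give the cis-cyclohexene. The new quaternary stereocentre C4 is set in the intermolecular Michael step under control of C5: with C5–H eclipsing the enolate double bond (allylic 1,3-strain) the acceptor approaches the face turned toward C6 and away from the quaternary C10, which places C19 on the β face (axial CO2Me, cis to C20) once the ring has closed. The step needs chemoselectivity (enolate before ylide, phosphonium salt before aldehyde), secured by the non-enolisable aldehyde and by the C9 ketone being masked as the C9=C11 alkene, and it needs facial selectivity at C4, secured by the size difference between C6H2 and the fully substituted C10.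

Step 9
Reactants: 13 methyl 12,13,14,15,16-pentanorlabda-1,7,9(11)-trien-19-oate
Product: 15 methyl 13-oxo-14,15-dinorlabda-1,7-dien-19-oate (9α-H), via B-alkyl-9-borabicyclononane 14 (not isolated)
Conditions: 9-BBN (1.5 equiv), THF, 60 °C; BrCH2COCH3, potassium 2,6-di-tert-butylphenoxide, THF, 0 °C → rt
Reagents that add atoms: bromoacetone, CC(=O)CBr
Why: 9-BBN should add only to the exocyclic C9=C11 terminus (cyclohexene-type alkenes are far slower) from the α face anti to the axial C20 methyl, which sets 9α-H, and the borane is then alkylated by the bromoacetone enolate through a 1,2-metallate shift (organoborane α-alkylation of an α-halo ketone) to add C12, C13 and a methyl.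

Step 10
Reactants: 15 methyl 13-oxo-14,15-dinorlabda-1,7-dien-19-oate
Product: 16 methyl 13-oxo-14,15-dinorlabd-7-en-19-oate
Conditions: H2 (1 atm), RhCl(PPh3)3 (10 mol%), benzene/EtOH, rt
Reagents that add atoms: none
Why: Homogeneous hydrogenation with RhCl(PPh3)3 should saturate the cis-disubstituted C1=C2 bond left by the Wittig closure and spare the trisubstituted C7=C8 bond and the ketone.

Step 11
Reactants: 16 methyl 13-oxo-14,15-dinorlabd-7-en-19-oate
Product: 18 methyl 15,16-dinorlabd-7-en-13-yn-19-oate, via enol diethyl phosphate 17 (not isolated)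
Conditions: LiN(iPr)2 (1.1 equiv), THF, −78 °C; ClP(O)(OEt)2, −78 °C → rt; LiN(iPr)2 (2.5 equiv), −78 °C → rt
Reagents that add atoms: none
Why: Kinetic enolisation on the methyl side, O-phosphorylation and base-induced elimination (methyl ketone to terminal alkyne via the enol phosphate) should give the C13≡C14 alkyne, a side-chain precursor inert to the next two steps, and the C19 ester has no α-hydrogen and is shielded.

Step 12
Reactants: 18 methyl 15,16-dinorlabd-7-en-13-yn-19-oate
Product: 19 methyl 7α,8α-epoxy-15,16-dinorlabd-13-yn-19-oate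
Conditions: mCPBA, NaHCO3, CH2Cl2, 0 °C
Reagents that add atoms: 3-chloroperoxybenzoic acid, OOC(=O)c1cccc(Cl)c1
Why: Prilezhaev epoxidation should occur only at the electron-rich trisubstituted C7=C8 bond (the terminal alkyne is far less reactive) and from the α face, because the β face is screened by the axial C20 methyl and the C9 substituent.

Step 13
Reactants: 19 methyl 7α,8α-epoxy-15,16-dinorlabd-13-yn-19-oate
Product: 20 methyl 7α-hydroxy-15,16-dinorlabd-8(17)-en-13-yn-19-oate
Conditions: Et2AlCl, lithium 2,2,6,6-tetramethylpiperidide, toluene, 0 °C → rt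
Reagents that add atoms: none
Why: The aluminium amide formed in the flask coordinates the oxirane oxygen and removes a proton from the C17 methyl (the alkyl group cis to the oxirane hydrogen) in a cyclic syn-elimination, which should give the exocyclic allylic alcohol with the C7–O bond and its α configuration retained.

Step 14
Reactants: 20 methyl 7α-hydroxy-15,16-dinorlabd-8(17)-en-13-yn-19-oate
Product: 22 methyl 7α,15-dihydroxylabda-8(17),13E-dien-19-oate, via alkenyldimethylalane 21 (not isolated)
Conditions: Me3Al, Cp2ZrCl2 (25 mol%), CH2Cl2, 0 °C → rt; n-BuLi, THF, −78 °C; (CH2O)n, −78 °C → rt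
Reagents that add atoms: trimethylaluminium, C[Al](C)C; formaldehyde (as paraformaldehyde), C=O
Why: Zirconium-catalysed syn-carboalumination of the terminal alkyne (Negishi carboalumination) puts the new methyl (C16) on C13 and aluminium on C14, and hydroxymethylation of the derived aluminate with retention adds C15, so the 13E geometry is fixed by the syn addition.

Step 15
Reactants: 22 methyl 7α,15-dihydroxylabda-8(17),13E-dien-19-oate
Product: 23 methyl 15-(tert-butyldimethylsilyloxy)-7α-hydroxylabda-8(17),13E-dien-19-oate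
Conditions: TBSCl, imidazole, CH2Cl2, −20 °C
Reagents that add atoms: tert-butyldimethylsilyl chloride, CC(C)(C)[Si](C)(C)Cl
Why: The primary allylic C15 hydroxyl should be silylated selectively over the hindered axial secondary C7 hydroxyl.

Step 16
Reactants: 23 methyl 15-(tert-butyldimethylsilyloxy)-7α-hydroxylabda-8(17),13E-dien-19-oate
Product: 24 methyl 7β-acetoxy-15-(tert-butyldimethylsilyloxy)labda-8(17),13E-dien-19-oate
Conditions: PPh3, DIAD, AcOH, toluene, 0 °C → rt
Reagents that add atoms: acetic acid, CC(=O)O
Why: Mitsunobu esterification should displace the activated axial 7α-oxygen by acetate with SN2 inversion, which installs the equatorial 7β-acetate directly.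

Step 17
Reactants: 24 methyl 7β-acetoxy-15-(tert-butyldimethylsilyloxy)labda-8(17),13E-dien-19-oate
Product: 25 methyl 7β-acetoxy-15-hydroxylabda-8(17),13E-dien-19-oate (target)
Conditions: HF·pyridine, THF, 0 °C
Reagents that add atoms: none
Why: Fluoride-driven cleavage of the primary silyl ether under mildly acidic conditions should free the C15 alcohol without acyl migration or loss of the C7 acetate and the C19 methyl ester.

**Compound list**

1 | (R)-(−)-carvone, (5R)-2-methyl-5-(prop-1-en-2-yl)cyclohex-2-en-1-one | CC1=CC[C@@H](C(C)=C)CC1=O | starting material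
2 | (5R)-2,6-dimethyl-5-(prop-1-en-2-yl)cyclohex-2-en-1-one (both C6 epimers) | CC1=CC[C@@H](C(C)=C)C(C)C1=O | intermediate
3 | trimethylsilyl dienol ether of 2, (5S)-2,6-dimethyl-5-(prop-1-en-2-yl)-1-(trimethylsilyloxy)cyclohexa-1(6),2-diene | CC1=CC[C@@H](C(C)=C)C(C)=C1O[Si](C)(C)C | intermediate
4 | 6-(dimethoxymethyl)-2,6-dimethyl-5-(prop-1-en-2-yl)cyclohex-2-en-1-one, CH(OMe)2 trans and methyl cis to isopropenyl | CC1=CC[C@@H](C(C)=C)[C@](C)(C(OC)OC)C1=O | intermediate
5 | 5-(dimethoxymethyl)-1,5-dimethyl-6-methylidene-4-(prop-1-en-2-yl)cyclohexene, same relative configuration | CC1=CC[C@@H](C(C)=C)[C@](C)(C(OC)OC)C1=C | intermediate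
6 | B-alkyl-9-borabicyclo[3.3.1]nonane from hydroboration of the isopropenyl group of 5 | CC1=CC[C@@H](C(C)CB2C3CCCC2CCC3)[C@](C)(C(OC)OC)C1=C | intermediate
7 | 2-[2-(dimethoxymethyl)-2,4-dimethyl-3-methylidenecyclohex-4-en-1-yl]propan-1-ol (both C4 epimers) | CC1=CC[C@@H](C(C)CO)[C@](C)(C(OC)OC)C1=C | intermediate
8 | 2-[2-(dimethoxymethyl)-2,4-dimethyl-3-methylidenecyclohex-4-en-1-yl]propanoic acid | CC1=CC[C@@H](C(C)C(=O)O)[C@](C)(C(OC)OC)C1=C | intermediate
9 | methyl 2-[2-(dimethoxymethyl)-2,4-dimethyl-3-methylidenecyclohex-4-en-1-yl]propanoate | CC1=CC[C@@H](C(C)C(=O)OC)[C@](C)(C(OC)OC)C1=C | intermediate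
10 | methyl 2-(2-formyl-2,4-dimethyl-3-methylidenecyclohex-4-en-1-yl)propanoate | CC1=CC[C@@H](C(C)C(=O)OC)[C@](C)(C=O)C1=C | intermediate
11 | lithium ester enolate of 10 | CC1=CC[C@@H](C(C)=C(O[Li])OC)[C@](C)(C=O)C1=C | intermediate
12 | phosphorus ylide from Michael addition of 11 to the vinylphosphonium salt (C4 quaternary, ylide carbon C2) | CC1=CC[C@@H]([C@](C)(CC=P(c2ccccc2)(c2ccccc2)c2ccccc2)C(=O)OC)[C@](C)(C=O)C1=C | intermediate
13 | methyl 12,13,14,15,16-pentanorlabda-1,7,9(11)-trien-19-oate (5α-H, 10β-methyl, 4β-axial CO2Me) | CC1=CC[C@@H]2[C@](C)(C=CC[C@]2(C)C(=O)OC)C1=C | intermediate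
14 | methyl 11-(9-borabicyclo[3.3.1]nonan-9-yl)-12,13,14,15,16-pentanorlabda-1,7-dien-19-oate (9α-H) | CC1=CC[C@@H]2[C@](C)(C=CC[C@]2(C)C(=O)OC)[C@H]1CB1C2CCCC1CCC2 | intermediate
15 | methyl 13-oxo-14,15-dinorlabda-1,7-dien-19-oate | CC1=CC[C@@H]2[C@](C)(C=CC[C@]2(C)C(=O)OC)[C@H]1CCC(C)=O | intermediate
16 | methyl 13-oxo-14,15-dinorlabd-7-en-19-oate | CC1=CC[C@@H]2[C@](C)(CCC[C@]2(C)C(=O)OC)[C@H]1CCC(C)=O | intermediate
17 | enol diethyl phosphate of 16 (terminal C13=CH2 enol) | CC1=CC[C@@H]2[C@](C)(CCC[C@]2(C)C(=O)OC)[C@H]1CCC(=C)OP(=O)(OCC)OCC | intermediate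
18 | methyl 15,16-dinorlabd-7-en-13-yn-19-oate | CC1=CC[C@@H]2[C@](C)(CCC[C@]2(C)C(=O)OC)[C@H]1CCC#C | intermediate
19 | methyl 7α,8α-epoxy-15,16-dinorlabd-13-yn-19-oate | C[C@@]12O[C@@H]1C[C@@H]3[C@](C)(CCC[C@]3(C)C(=O)OC)[C@H]2CCC#C | intermediate
20 | methyl 7α-hydroxy-15,16-dinorlabd-8(17)-en-13-yn-19-oate | C=C1[C@H](O)C[C@@H]2[C@](C)(CCC[C@]2(C)C(=O)OC)[C@H]1CCC#C | intermediate
21 | (13E)-14-dimethylalanyl alkene with the C7 oxygen as its dimethylaluminium alkoxide | C=C1[C@H](O[Al](C)C)C[C@@H]2[C@](C)(CCC[C@]2(C)C(=O)OC)[C@H]1CC/C(C)=C/[Al](C)C | intermediate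
22 | methyl 7α,15-dihydroxylabda-8(17),13E-dien-19-oate | C=C1[C@H](O)C[C@@H]2[C@](C)(CCC[C@]2(C)C(=O)OC)[C@H]1CC/C(C)=C/CO | intermediate
23 | methyl 15-(tert-butyldimethylsilyloxy)-7α-hydroxylabda-8(17),13E-dien-19-oate | C=C1[C@H](O)C[C@@H]2[C@](C)(CCC[C@]2(C)C(=O)OC)[C@H]1CC/C(C)=C/CO[Si](C)(C)C(C)(C)C | intermediate
24 | methyl 7β-acetoxy-15-(tert-butyldimethylsilyloxy)labda-8(17),13E-dien-19-oate | C=C1[C@@H](OC(C)=O)C[C@@H]2[C@](C)(CCC[C@]2(C)C(=O)OC)[C@H]1CC/C(C)=C/CO[Si](C)(C)C(C)(C)C | intermediate
25 | methyl 7β-acetoxy-15-hydroxylabda-8(17),13E-dien-19-oate | C=C1[C@@H](OC(C)=O)C[C@@H]2[C@](C)(CCC[C@]2(C)C(=O)OC)[C@H]1CC/C(C)=C/CO | target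

**Step count**

Total step count: 17. Longest linear sequence: 17 steps, fully linear from (R)-carvone.

**Steps most likely to fail**

Step 8. The free aldehyde may be consumed by carbonyl addition of the enolate (intermolecular aldol) before the hindered tetrasubstituted enolate has added to the phosphonium salt. The fallback sets out from acetal ester 9, so base and aldehyde never meet. LiN(iPr)2 then allyl bromide should give methyl 2-[2-(dimethoxymethyl)-2,4-dimethyl-3-methylidenecyclohex-4-en-1-yl]-2-methylpent-4-enoate F1, with C3–C4 formed under the same enolate-face control. PPTS in acetone/water should then give the aldehyde methyl 2-(2-formyl-2,4-dimethyl-3-methylidenecyclohex-4-en-1-yl)-2-methylpent-4-enoate F2. Ph3P=CH2 should convert the C1 aldehyde into the vinyl compound methyl 2-(2-ethenyl-2,4-dimethyl-3-methylidenecyclohex-4-en-1-yl)-2-methylpent-4-enoate F3. Ring-closing metathesis of the vinyl and allyl groups with the first-generation Grubbs catalyst RuCl2(PCy3)2(=CHPh) should form C1=C2 and come back to the route at 13.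

Step 9. Boron-to-carbon migration of the hindered β-branched primary alkyl group may be too slow, so that the borane is protonolysed instead of alkylated. The fallback sets out from 13. 9-BBN then NaOH/H2O2 should give methyl 11-hydroxy-12,13,14,15,16-pentanorlabda-1,7-dien-19-oate F4. H2 with RhCl(PPh3)3 should give methyl 11-hydroxy-12,13,14,15,16-pentanorlabd-7-en-19-oate F5. I2, PPh3 and imidazole (Appel-type iodination) should give methyl 11-iodo-12,13,14,15,16-pentanorlabd-7-en-19-oate F6. SN2 displacement with 3-lithio-1-(trimethylsilyl)propyne should give methyl 14-(trimethylsilyl)-15,16-dinorlabd-7-en-13-yn-19-oate F7. K2CO3 in MeOH should remove the silyl group and come back to the route at 18.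

Step 16. Acetate may attack the exocyclic C17 terminus with allylic transposition, or elimination may occur, in place of direct inversion at C7. The fallback sets out from 23. Dess–Martin periodinane should give the enone methyl 15-(tert-butyldimethylsilyloxy)-7-oxolabda-8(17),13E-dien-19-oate F8. Luche reduction (NaBH4, CeCl3·7H2O, MeOH, −78 °C), with axial hydride delivery from the α face, should give the equatorial alcohol methyl 15-(tert-butyldimethylsilyloxy)-7β-hydroxylabda-8(17),13E-dien-19-oate F9. Ac2O, DMAP and pyridine should then come back to the route at 24.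

**Further compounds**

F1 | step 8 | methyl 2-[2-(dimethoxymethyl)-2,4-dimethyl-3-methylidenecyclohex-4-en-1-yl]-2-methylpent-4-enoate | CC1=CC[C@@H]([C@](C)(CC=C)C(=O)OC)[C@](C)(C(OC)OC)C1=C
F2 | step 8 | methyl 2-(2-formyl-2,4-dimethyl-3-methylidenecyclohex-4-en-1-yl)-2-methylpent-4-enoate | CC1=CC[C@@H]([C@](C)(CC=C)C(=O)OC)[C@](C)(C=O)C1=C
F3 | step 8 | methyl 2-(2-ethenyl-2,4-dimethyl-3-methylidenecyclohex-4-en-1-yl)-2-methylpent-4-enoate | CC1=CC[C@@H]([C@](C)(CC=C)C(=O)OC)[C@](C)(C=C)C1=C
F4 | step 9 | methyl 11-hydroxy-12,13,14,15,16-pentanorlabda-1,7-dien-19-oate | CC1=CC[C@@H]2[C@](C)(C=CC[C@]2(C)C(=O)OC)[C@H]1CO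
F5 | step 9 | methyl 11-hydroxy-12,13,14,15,16-pentanorlabd-7-en-19-oate | CC1=CC[C@@H]2[C@](C)(CCC[C@]2(C)C(=O)OC)[C@H]1CO
F6 | step 9 | methyl 11-iodo-12,13,14,15,16-pentanorlabd-7-en-19-oate | CC1=CC[C@@H]2[C@](C)(CCC[C@]2(C)C(=O)OC)[C@H]1CI
F7 | step 9 | methyl 14-(trimethylsilyl)-15,16-dinorlabd-7-en-13-yn-19-oate | CC1=CC[C@@H]2[C@](C)(CCC[C@]2(C)C(=O)OC)[C@H]1CCC#C[Si](C)(C)C
F8 | step 16 | methyl 15-(tert-butyldimethylsilyloxy)-7-oxolabda-8(17),13E-dien-19-oate | C=C1C(=O)C[C@@H]2[C@](C)(CCC[C@]2(C)C(=O)OC)[C@H]1CC/C(C)=C/CO[Si](C)(C)C(C)(C)C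
F9 | step 16 | methyl 15-(tert-butyldimethylsilyloxy)-7β-hydroxylabda-8(17),13E-dien-19-oate | C=C1[C@@H](O)C[C@@H]2[C@](C)(CCC[C@]2(C)C(=O)OC)[C@H]1CC/C(C)=C/CO[Si](C)(C)C(C)(C)C
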